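What I want left in the flask at the end is the open intermediate itself, and it is a leftover that wastes away while it waits.

| setting | Thursday's | Tuesday's | Monday's | Friday's |
|---|---|---|---|---|
| substrate | 0.17 M | 0.17 M | 0.17 M | 0.17 M |
| partner A | 0.425 M | 0.425 M | 0.425 M (fed, over 20.0 min) | 0.425 M |
| partner B | 0.204 M (fed, over 20.0 min) | 0.204 M | 0.204 M | 0.204 M |
| time | 20 min | 20 min | 20 min |  |
| remark | a stirred flask in which partner B is dosed at a steady rate over 20.0 min without added volume, worked up at 20 min | everything together in a closed stirred flask, run for 20 min | all but partner A at the start; partner A goes in evenly over 20.0 min, the run ends at 20 min | one stirred flow tank at steady state, fed with the mixture as stated, mean residence time 20 min |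

    partner B + partner A → second intermediate (k1 = 0.010 M⁻¹ s⁻¹)
    2 second intermediate → homo product (k2 = 0.044 M⁻¹ s⁻¹)
    substrate + partner B → open intermediate (k3 = 0.097 M⁻¹ s⁻¹)
    open intermediate + second intermediate → target (k4 = 0.023 M⁻¹ s⁻¹)
    open intermediate → side product (k5 = 6.4 × 10⁻⁴ s⁻¹)

- where a step has two of a species, its rate is k times that concentration squared, and two are used at each turn
- the stated concentrations are those of everything mixed, before any reaction; amounts are the same in each set-up
- the feed brings no volume worth counting
- run time (Thursday's): 20 min

- the set-up with the highest amount of open intermediate at the outlet or at the end, in percent of the substrate put in ("none" if the first two lie within 2 percentage points) (Thursday's / Tuesday's / Monday's / Friday's / none)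
- amount of open intermediate at the outlet or at the end, in percent of the substrate put in, Thursday's
- amount of open intermediate at the outlet or at the end, in percent of the substrate put in, Tuesday's
- amount of open intermediate at the outlet or at the end, in percent of the substrate put in, Monday's
- amount of open intermediate at the outlet or at the end, in percent of the substrate put in, Friday's

The open intermediate turns into side product by itself, with a mean lifetime of 26.0 min, so I fold that rate constant and the run time into one number:

N = 6.4 × 10⁻⁴ s⁻¹ × 20 min = 0.768

This N is the length of the run counted in lifetimes of the open intermediate on the side-product step. From it I get the share that escapes this decay, depending on when the material is made: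

made at the start: exp(−N) = 46.4%

made evenly along the run: (1 − exp(−N))/N = 69.8%

held in a stirred tank: 1/(1 + N) = 56.6%

With partner B at its charged concentration, the substrate's half-life on the step that makes the open intermediate is 0.584 min, much shorter than the run. So Tuesday's and Monday's both make their open intermediate early and take the first share. Thursday's doses partner B evenly and takes the second, so I put Thursday's first.

One number is not enough, though. N gives Tuesday's and Monday's the same share, and it ignores capture by the second intermediate. That second intermediate needs partner A, so I expect capture to cost Monday's, where partner A is fed, less than Tuesday's. These shares are survival figures, not yields.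

The forecast differs from them: Thursday's first, with 37% for Thursday's, 28% for Tuesday's, 32% for Monday's and 30% for Friday's. Its ground is that “Dosing partner B keeps the open intermediate young at the end”.

The simulation puts Thursday's first, with 42.6%, against 27.9% for Tuesday's, 39.6% for Monday's, 7.6 percentage points above the forecast, and 29.8% for Friday's. Monday's stands below its share of 46.4%, and in Monday's the side-product step uses open intermediate faster than capture does, by a factor of 58 at 0.746 min and 3.5 at 20.0 min. Read at 50 min, the same Monday's flask has run 1.92 lifetimes, which gives a share of 14.7% for material made at the start, and it holds 10.9%.

The numbers belong to no real substance; the result is computed.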